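**Retrosynthetic overview**
- The target is a depside. The key disconnection is the aryl ester C–O bond, giving olivetolic acid (phenol partner, reacting at its 4-OH) and 2,4-dimethoxy-6-pentylbenzoic acid (acyl partner).
- The free CO2H and 2-OH of olivetolic acid are masked only inside the coupling flask, as a boron chelate, so no separate protection or deprotection steps are needed.
- Olivetolic acid comes from olivetol by direct C-carboxylation; the dimethoxy acid comes from olivetol dimethyl ether by formylation and oxidation.
- No ring is built. Both benzene rings are bought, the two fragments are made separately, and they are joined in the last step.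

Assumption: the target has no stereocentre and no stable stereogenic axis, so it is achiral and "single enantiomer" requires no stereocontrol.

**Step 1**
Reactants: 1 olivetol (5-pentylbenzene-1,3-diol)
Product: 3 olivetolic acid (2,4-dihydroxy-6-pentylbenzoic acid), via magnesium olivetolate chelate 2 (not isolated)
Conditions: MMC (2 M in DMF, 6 equiv), N2, 120 °C, 3 h; then ice-cold 2 M HCl
Reagents that add atoms: methylmagnesium carbonate (methoxymagnesium methyl carbonate, Stiles reagent), COC(=O)O[Mg]OC
Why: Kolbe–Schmitt-type carboxylation with Stiles reagent, in which the magnesium phenoxide is C-carboxylated ortho to one OH and para to the other and the equilibrium is pulled forward by the six-membered magnesium salicylate chelate 2; cold acidification frees the acid without decarboxylation, and no stereocentre is formed.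

**Step 2**
Reactants: 4 1,3-dimethoxy-5-pentylbenzene (olivetol dimethyl ether)
Product: 6 2,4-dimethoxy-6-pentylbenzaldehyde, via aryl iminium chloride 5 (not isolated)
Conditions: POCl3 (1.3 equiv), DMF, 0 °C → 70 °C, 3 h; then ice/H2O, rt
Reagents that add atoms: N,N-dimethylformamide, CN(C)C=O; water, O
Why: Vilsmeier–Haack formylation, in which the bulky chloroiminium electrophile attacks the position para to one OMe and ortho to the other (next to the pentyl group) rather than the more crowded position between the two OMe groups, and water hydrolyses iminium 5 to the aldehyde.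

**Step 3**
Reactants: 6 2,4-dimethoxy-6-pentylbenzaldehyde
Product: 7 2,4-dimethoxy-6-pentylbenzoic acid
Conditions: NaClO2, NaH2PO4, 2-methyl-2-butene, t-BuOH/THF/H2O, 0 °C → rt
Reagents that add atoms: sodium chlorite, [Na+].[O-]Cl=O
Why: Pinnick (Lindgren) oxidation, in which chlorous acid adds to the aldehyde and fragments to the acid while 2-methyl-2-butene traps HOCl so that the electron-rich ring is not chlorinated; the ethers and the alkyl chain are inert.

**Step 4**
Reactants: 3 olivetolic acid; 7 2,4-dimethoxy-6-pentylbenzoic acid
Product: 11 4-[(2,4-dimethoxy-6-pentylbenzoyl)oxy]-2-hydroxy-6-pentylbenzoic acid (target, achiral), via phenylboronate chelate 8 (not isolated), via acid chloride 9 (not isolated), via chelated depside 10 (not isolated)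
Conditions: (i) 3, PhB(OH)2 (1.05 equiv), 4 Å MS, CH2Cl2, 40 °C, 2 h; (ii) separately 7, (COCl)2, cat. DMF, CH2Cl2, 0 °C → rt, evaporate; (iii) crude 9 added to 8, Et3N (2.5 equiv), DMAP (10 mol%), 0 °C → rt; (iv) THF/1 M HCl, rt, 30 min; chromatography
Reagents that add atoms: none
Why: Proposed new method: boronic-acid-templated, site-selective acylation of an unprotected 2,4-dihydroxybenzoic acid. PhB(OH)2 condenses with the salicylic acid unit of 3 (2-OH plus CO2H) to the six-membered benzodioxaborinone 8, which ties up the carboxyl and the ortho-OH in one traceless mask and leaves the 4-OH as the only free nucleophile. Et3N forms the 4-phenoxide (made more acidic by the para acyloxyboron group) and also coordinates boron, which switches off the acyloxyborane as an acyl donor. The phenoxide attacks the hindered but easily ionised acid chloride 9 (DMAP relay, acylium-like) to form the depside C–O bond in 10, and mild aqueous acid then hydrolyses both B–O bonds to release the free acid 11. The closest known reaction types are transient boronate masking of diols for site-selective acylation and the classical 4-O-acylation of benzyl 2,4-dihydroxybenzoates in depside synthesis; benzodioxaborinone formation from salicylic acids is known, but its use as an in situ mask for esterification is the untested part.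

**Compound list**
1 | olivetol (5-pentylbenzene-1,3-diol) | CCCCCc1cc(O)cc(O)c1 | starting material
2 | magnesium olivetolate chelate (Mg bound to the carboxylate O and the ortho-phenoxide O of 2,4-dihydroxy-6-pentylbenzoate, six-membered ring, 4-OH free, drawn 1:1) | CCCCCc1cc(O)cc2O[Mg]OC(=O)c12 | intermediate
3 | olivetolic acid (2,4-dihydroxy-6-pentylbenzoic acid) | CCCCCc1cc(O)cc(O)c1C(=O)O | intermediate
4 | 1,3-dimethoxy-5-pentylbenzene | CCCCCc1cc(OC)cc(OC)c1 | starting material
5 | N-[(2,4-dimethoxy-6-pentylphenyl)methylidene]-N-methylmethanaminium chloride (aryl iminium salt, drawn as the chloride) | CCCCCc1cc(OC)cc(OC)c1C=[N+](C)C.[Cl-] | intermediate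
6 | 2,4-dimethoxy-6-pentylbenzaldehyde | CCCCCc1cc(OC)cc(OC)c1C=O | intermediate
7 | 2,4-dimethoxy-6-pentylbenzoic acid | CCCCCc1cc(OC)cc(OC)c1C(=O)O | intermediate
8 | 7-hydroxy-5-pentyl-2-phenyl-4H-1,3,2-benzodioxaborin-4-one (phenylboronate chelate of olivetolic acid) | CCCCCc1cc(O)cc2OB(c3ccccc3)OC(=O)c12 | intermediate
9 | 2,4-dimethoxy-6-pentylbenzoyl chloride | CCCCCc1cc(OC)cc(OC)c1C(Cl)=O | intermediate
10 | 4-oxo-5-pentyl-2-phenyl-4H-1,3,2-benzodioxaborin-7-yl 2,4-dimethoxy-6-pentylbenzoate (boron-chelated depside) | CCCCCc1cc(OC(=O)c3c(CCCCC)cc(OC)cc3OC)cc2OB(c4ccccc4)OC(=O)c12 | intermediate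
11 | 4-[(2,4-dimethoxy-6-pentylbenzoyl)oxy]-2-hydroxy-6-pentylbenzoic acid (achiral) | CCCCCc1cc(OC(=O)c2c(CCCCC)cc(OC)cc2OC)cc(O)c1C(=O)O | target

**Step count**
Total steps: 4. Longest linear sequence: 3 (4 → 6 → 7 → 11; steps 2, 3 and 4).

**Steps most likely to fail, with fallbacks**

Step 4 (the proposed new step). Risks are incomplete chelation (free CO2H then gives mixed anhydrides), B–O exchange during acylation that leads to oligomers, and slow acylation by the hindered acyl donor. The fallback uses known chemistry and sets out from 3 and 7. The carboxylate of 3 is alkylated selectively with BnBr and KHCO3 in DMF at rt to give benzyl 2,4-dihydroxy-6-pentylbenzoate F3. Its 4-OH (the 2-OH is hydrogen-bonded to the ester) is acylated with acid 7 using TFAA in toluene at rt to give benzyl 4-[(2,4-dimethoxy-6-pentylbenzoyl)oxy]-2-hydroxy-6-pentylbenzoate F4. Hydrogenolysis (H2, Pd/C, EtOAc) then removes the benzyl group, and the route comes back at 11.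

Step 1. Risks are modest conversion, some carboxylation between the two OH groups (the 2,6-dihydroxy-4-pentyl isomer) and decarboxylation on work-up. I am fairly confident this carboxylation is precedented, but its regioselectivity on unsubstituted olivetol is the least certain point among the conventional steps. The fallback sets out from 1. Vilsmeier–Haack formylation (POCl3, DMF, 0 °C → rt, aqueous hydrolysis) gives 2,4-dihydroxy-6-pentylbenzaldehyde F1, and Lindgren oxidation (NaClO2, sulfamic acid, aqueous dioxane, 0–10 °C) converts it to the acid, so the route comes back at 3.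

Step 2. The risk is formation of the regioisomeric aldehyde (formyl between the two OMe groups) and a difficult separation. The fallback sets out from 4. NBS in MeCN at 0 °C brominates para to one methoxy group to give 2-bromo-1,5-dimethoxy-3-pentylbenzene F2. Bromine–lithium exchange (n-BuLi, THF, −78 °C) followed by a CO2 quench and acidic work-up gives the acid directly, so the route comes back at 7 and step 3 is bypassed.

**Further compounds**
F1 | step 1 | 2,4-dihydroxy-6-pentylbenzaldehyde | CCCCCc1cc(O)cc(O)c1C=O
F2 | step 2 | 2-bromo-1,5-dimethoxy-3-pentylbenzene | CCCCCc1cc(OC)cc(OC)c1Br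
F3 | step 4 | benzyl 2,4-dihydroxy-6-pentylbenzoate | CCCCCc1cc(O)cc(O)c1C(=O)OCc2ccccc2
F4 | step 4 | benzyl 4-[(2,4-dimethoxy-6-pentylbenzoyl)oxy]-2-hydroxy-6-pentylbenzoate | CCCCCc1cc(OC(=O)c2c(CCCCC)cc(OC)cc2OC)cc(O)c1C(=O)OCc3ccccc3
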